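**Strategy**

The target is a benzofuran whose furan ring carries, next to O1, a 4-hydroxyphenyl group on C2 and a 2,4-dihydroxybenzoyl group on C3. The plan cuts O1–C2, C3–C(=O) and C(=O)–aryl at once: a palladium-catalysed carbonylative annulation unites an ortho-alkynylphenol, an aryl iodide and CO, closing the furan ring and building the diaryl ketone in a single operation. The precursor is a benzyl-protected dihydrochalcone, assembled from two benzylated building blocks, whose ring A carries a (4-benzyloxyphenyl)ethynyl group at C3' beside the only free hydroxyl, O2'; its ketone becomes the C7 acyl group. Hydrogenolysis of six benzyl ethers completes the synthesis.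

Key step: step 8

**Remarks on the chemistry**

- Locants: open-chain compounds carry dihydrochalcone locants (ring A is the acylated phloroglucinol ring with primed locants, ring B the 4-oxygenated phenyl ring). From step 8 on, benzofuran locants apply: C1' becomes C7, O2' becomes O1, C3' becomes C3a, C4' becomes C4 and C6' becomes C6.
- Assumption: 1-[2,4-bis(benzyloxy)-6-hydroxyphenyl]ethan-1-one and 4-(benzyloxy)benzaldehyde are taken as catalogue compounds.
- Protecting-group pattern: the three benzyl ethers of the dihydrochalcone arrive with the two building blocks, so no hydroxyl of a free polyphenol has to be told apart. The one free hydroxyl is the hydrogen-bonded O2', which later becomes O1.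
- Acetate mask: O2' is held as an acetate during the alkyne coupling, because free ortho-iodophenols tend to close to 3-unsubstituted benzofurans under copper/amine conditions.
- The target has no stereocentre; the E double bond of the chalcone is removed in step 2. Transient species (the aldol adduct of step 1, organopalladium species of the catalytic cycles) are described in the Why lines and are not numbered.

**Route**

Step 1
Reactants: 1 1-[2,4-bis(benzyloxy)-6-hydroxyphenyl]ethan-1-one; 2 4-(benzyloxy)benzaldehyde
Product: 3 (2E)-1-[2,4-bis(benzyloxy)-6-hydroxyphenyl]-3-[4-(benzyloxy)phenyl]prop-2-en-1-one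
Conditions: KOH (aq. 50%, 5 equiv), EtOH–THF, 25 °C; then aq. HCl, 0 °C
Reagents that add atoms: none
Why: Claisen–Schmidt condensation, in which the methyl ketone enolate adds to the non-enolisable aldehyde and the aldol adduct loses water by E1cB elimination to the conjugated enone of the thermodynamically favoured E geometry, while the strongly basic medium holds the product as its open phenoxide and cold acidification avoids closure to the flavanone.

Step 2
Reactants: 3 (2E)-1-[2,4-bis(benzyloxy)-6-hydroxyphenyl]-3-[4-(benzyloxy)phenyl]prop-2-en-1-one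
Product: 4 1-[2,4-bis(benzyloxy)-6-hydroxyphenyl]-3-[4-(benzyloxy)phenyl]propan-1-one
Conditions: H2 (4 bar), RhCl(PPh3)3 (5 mol%), toluene–EtOH, 50 °C
Reagents that add atoms: none
Why: Homogeneous hydrogenation with RhCl(PPh3)3 should saturate the disubstituted C=C bond of the enone and leave the aryl benzyl ethers, the ketone and the arenes untouched, a selectivity that palladium on carbon would not guarantee.

Step 3
Reactants: 4 1-[2,4-bis(benzyloxy)-6-hydroxyphenyl]-3-[4-(benzyloxy)phenyl]propan-1-one
Product: 5 1-[4,6-bis(benzyloxy)-2-hydroxy-3-iodophenyl]-3-[4-(benzyloxy)phenyl]propan-1-one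
Conditions: NIS (1.05 equiv), DMF, 0 °C to 25 °C
Reagents that add atoms: N-iodosuccinimide, O=C1CCC(=O)N1I
Why: Electrophilic aromatic iodination of ring A, the most electron-rich ring, should occur at C3', ortho to the hydrogen-bonded hydroxyl and para to the 6'-benzyloxy group, which is the usual preference of chelated 2-hydroxy-4,6-dialkoxyaryl ketones, whereas C5' is shielded between two benzyloxy groups and ring B is far less activated.

Step 4
Reactants: 5 1-[4,6-bis(benzyloxy)-2-hydroxy-3-iodophenyl]-3-[4-(benzyloxy)phenyl]propan-1-one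
Product: 6 3,5-bis(benzyloxy)-2-{3-[4-(benzyloxy)phenyl]propanoyl}-6-iodophenyl acetate
Conditions: Ac2O, Et3N, DMAP (cat.), CH2Cl2, 25 °C
Reagents that add atoms: acetic anhydride, CC(=O)OC(C)=O
Why: DMAP-catalysed O-acylation caps O2', so that the alkynylphenol cannot close to a 3-unsubstituted benzofuran under the copper and amine of the next step, and the aryl acetate is stable to Et3N.

Step 5
Reactants: 6 3,5-bis(benzyloxy)-2-{3-[4-(benzyloxy)phenyl]propanoyl}-6-iodophenyl acetate; 7 1-(benzyloxy)-4-ethynylbenzene
Product: 8 3,5-bis(benzyloxy)-2-{3-[4-(benzyloxy)phenyl]propanoyl}-6-{[4-(benzyloxy)phenyl]ethynyl}phenyl acetate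
Conditions: PdCl2(PPh3)2 (5 mol%), CuI (5 mol%), Et3N, THF (degassed), 45 °C
Reagents that add atoms: none
Why: Sonogashira coupling of an aryl iodide with a terminal alkyne, run with gentle heating because the iodide is electron-rich and flanked on both sides, should give the diarylalkyne, which cannot cyclise because no ortho hydroxyl is free.

Step 6
Reactants: 8 3,5-bis(benzyloxy)-2-{3-[4-(benzyloxy)phenyl]propanoyl}-6-{[4-(benzyloxy)phenyl]ethynyl}phenyl acetate
Product: 9 1-[4,6-bis(benzyloxy)-3-{[4-(benzyloxy)phenyl]ethynyl}-2-hydroxyphenyl]-3-[4-(benzyloxy)phenyl]propan-1-one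
Conditions: K2CO3 (cat.), MeOH–THF, 0 °C
Reagents that add atoms: none
Why: Carbonate-catalysed transesterification (Zemplén-type methanolysis) removes the aryl acetate, and the phenoxide released is conjugated to the ortho ketone and should not add to the triple bond at 0 °C, while benzyl ethers, ketone and alkyne are inert.

Step 7
Reactants: 10 1,3-bis(benzyloxy)benzene
Product: 11 2,4-bis(benzyloxy)-1-iodobenzene
Conditions: NIS (1.0 equiv), TFA (cat.), MeCN, 0 °C to 25 °C
Reagents that add atoms: N-iodosuccinimide, O=C1CCC(=O)N1I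
Why: Electrophilic aromatic iodination should take place at C4, which is ortho to one benzyloxy group and para to the other, since C2 between the two ethers is hindered and one equivalent of NIS limits twofold iodination.

Step 8
Reactants: 9 1-[4,6-bis(benzyloxy)-3-{[4-(benzyloxy)phenyl]ethynyl}-2-hydroxyphenyl]-3-[4-(benzyloxy)phenyl]propan-1-one; 11 2,4-bis(benzyloxy)-1-iodobenzene; 12 carbon monoxide
Product: 13 1-{4,6-bis(benzyloxy)-2-[4-(benzyloxy)phenyl]-3-[2,4-bis(benzyloxy)benzoyl]-1-benzofuran-7-yl}-3-[4-(benzyloxy)phenyl]propan-1-one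
Conditions: 11 (1.5 equiv), Pd(PPh3)4 (10 mol%), CO (ca. 1.5 bar), K2CO3, MeCN–THF, 0 °C to 45 °C
Reagents that add atoms: none
Why: Oxidative addition of 11 to zerovalent palladium and insertion of CO give an aroylpalladium iodide (divalent palladium) that binds the triple bond of 9 as a π-acid; the phenoxide at O2' then attacks the distal alkyne carbon anti to the metal, forming O1–C2, and the resulting 3-benzofuranyl(aroyl)palladium species reductively eliminates to make the C3–C(=O) bond and return zerovalent palladium, the aryl–C(=O) bond having been made at the insertion stage. The closest known reaction type is the palladium-catalysed carbonylative annulation of 2-alkynylphenols with aryl iodides and CO to 2-substituted 3-aroylbenzofurans. The furan ring is closed in the 5-endo-dig mode; a 4-exo closure at the proximal carbon is strained and no other hydroxyl is free, so only one ring can form. No stereocentre is created. The step must favour aroylation over three alternatives: direct arylation without CO, suppressed because the electron-rich ortho-benzyloxy arylpalladium inserts CO readily under a slight overpressure; proton-terminated closure to the 3-unsubstituted benzofuran, slow because the phenoxide is conjugated to the ortho ketone and is generated only after 11 and the catalyst have been stirred under CO; and O-aroylation of the phenoxide, hindered by its two ortho substituents.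

Step 9
Reactants: 13 1-{4,6-bis(benzyloxy)-2-[4-(benzyloxy)phenyl]-3-[2,4-bis(benzyloxy)benzoyl]-1-benzofuran-7-yl}-3-[4-(benzyloxy)phenyl]propan-1-one
Product: 14 1-[3-(2,4-dihydroxybenzoyl)-4,6-dihydroxy-2-(4-hydroxyphenyl)-1-benzofuran-7-yl]-3-(4-hydroxyphenyl)propan-1-one (CNP0181782.0)
Conditions: H2 (1 atm), 10% Pd/C, THF–MeOH, 25 °C
Reagents that add atoms: none
Why: Catalytic hydrogenolysis should cleave all six aryl benzyl ethers, while the two aryl ketones (each hydrogen-bonded to an ortho hydroxyl once freed) and the fully substituted, acyl-conjugated C2=C3 bond of the benzofuran are not expected to be reduced at one atmosphere and room temperature.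

**Compound list**

1 | 1-[2,4-bis(benzyloxy)-6-hydroxyphenyl]ethan-1-one | CC(=O)c1c(O)cc(OCc2ccccc2)cc1OCc1ccccc1 | starting material
2 | 4-(benzyloxy)benzaldehyde | O=Cc1ccc(OCc2ccccc2)cc1 | starting material
3 | (2E)-1-[2,4-bis(benzyloxy)-6-hydroxyphenyl]-3-[4-(benzyloxy)phenyl]prop-2-en-1-one | O=C(/C=C/c1ccc(OCc2ccccc2)cc1)c1c(O)cc(OCc2ccccc2)cc1OCc1ccccc1 | intermediate
4 | 1-[2,4-bis(benzyloxy)-6-hydroxyphenyl]-3-[4-(benzyloxy)phenyl]propan-1-one | O=C(CCc1ccc(OCc2ccccc2)cc1)c1c(O)cc(OCc2ccccc2)cc1OCc1ccccc1 | intermediate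
5 | 1-[4,6-bis(benzyloxy)-2-hydroxy-3-iodophenyl]-3-[4-(benzyloxy)phenyl]propan-1-one | O=C(CCc1ccc(OCc2ccccc2)cc1)c1c(O)c(I)c(OCc2ccccc2)cc1OCc1ccccc1 | intermediate
6 | 3,5-bis(benzyloxy)-2-{3-[4-(benzyloxy)phenyl]propanoyl}-6-iodophenyl acetate | CC(=O)Oc1c(I)c(OCc2ccccc2)cc(OCc2ccccc2)c1C(=O)CCc1ccc(OCc2ccccc2)cc1 | intermediate
7 | 1-(benzyloxy)-4-ethynylbenzene | C#Cc1ccc(OCc2ccccc2)cc1 | starting material
8 | 3,5-bis(benzyloxy)-2-{3-[4-(benzyloxy)phenyl]propanoyl}-6-{[4-(benzyloxy)phenyl]ethynyl}phenyl acetate | CC(=O)Oc1c(C#Cc2ccc(OCc3ccccc3)cc2)c(OCc2ccccc2)cc(OCc2ccccc2)c1C(=O)CCc1ccc(OCc2ccccc2)cc1 | intermediate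
9 | 1-[4,6-bis(benzyloxy)-3-{[4-(benzyloxy)phenyl]ethynyl}-2-hydroxyphenyl]-3-[4-(benzyloxy)phenyl]propan-1-one | O=C(CCc1ccc(OCc2ccccc2)cc1)c1c(O)c(C#Cc2ccc(OCc3ccccc3)cc2)c(OCc2ccccc2)cc1OCc1ccccc1 | intermediate
10 | 1,3-bis(benzyloxy)benzene | c1ccc(cc1)COc1cccc(OCc2ccccc2)c1 | starting material
11 | 2,4-bis(benzyloxy)-1-iodobenzene | Ic1ccc(OCc2ccccc2)cc1OCc1ccccc1 | intermediate
12 | carbon monoxide | [C-]#[O+] | starting material
13 | 1-{4,6-bis(benzyloxy)-2-[4-(benzyloxy)phenyl]-3-[2,4-bis(benzyloxy)benzoyl]-1-benzofuran-7-yl}-3-[4-(benzyloxy)phenyl]propan-1-one | O=C(CCc1ccc(OCc2ccccc2)cc1)c1c(OCc2ccccc2)cc(OCc2ccccc2)c2c(C(=O)c3ccc(OCc4ccccc4)cc3OCc3ccccc3)c(-c3ccc(OCc4ccccc4)cc3)oc12 | intermediate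
14 | 1-[3-(2,4-dihydroxybenzoyl)-4,6-dihydroxy-2-(4-hydroxyphenyl)-1-benzofuran-7-yl]-3-(4-hydroxyphenyl)propan-1-one | O=C(CCc1ccc(O)cc1)c1c(O)cc(O)c2c(C(=O)c3ccc(O)cc3O)c(-c3ccc(O)cc3)oc12 | target

**Step count**

Total steps: 9. Longest linear sequence: 8 (steps 1, 2, 3, 4, 5, 6, 8, 9); step 7 is a one-step side branch.

**Steps most likely to fail**

Step 8. What may go wrong: ring closure terminated by a proton instead of the aroyl group, or aryl transfer without uptake of CO, so that C3 is left without the ketone. Fallback, setting out from 9 and 11 and coming back at 13: ring closure and ketone formation would be separated. Iodine and NaHCO3 in MeCN at 25 °C would convert 9 by 5-endo-dig iodocyclisation into 1-{4,6-bis(benzyloxy)-2-[4-(benzyloxy)phenyl]-3-iodo-1-benzofuran-7-yl}-3-[4-(benzyloxy)phenyl]propan-1-one F1. Miyaura borylation of 11 (B2pin2, PdCl2(dppf), KOAc, dioxane, 80 °C) would give 2-[2,4-bis(benzyloxy)phenyl]-4,4,5,5-tetramethyl-1,3,2-dioxaborolane F2. A carbonylative Suzuki–Miyaura coupling of F1 with F2 under CO 12 (PdCl2(dppf), K2CO3, wet anisole, 80 °C) would then deliver 13.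

Step 5. What may go wrong: slow oxidative addition at the doubly flanked, electron-rich carbon–iodine bond, so that copper-mediated oxidative dimerisation of 7 or loss of the acetate takes over. Fallback, setting out from 6 and 7 and coming back at 8: a copper-free Negishi alkynylation. ZnBr2 and Et3N in THF would turn 7 into {[4-(benzyloxy)phenyl]ethynyl}zinc bromide F3, which would be coupled with 6 using Pd(PPh3)4 in THF at 25 to 50 °C to give 8; the organozinc reagent tolerates the acetate and the ketone.

Step 3. What may go wrong: poor site selectivity, that is attack at C5' between the two benzyloxy groups, or twofold iodination. Fallback, setting out from 4 and coming back at 5: the choice of site would be removed by symmetry. Benzylation of the last hydroxyl of 4 (benzyl bromide, Cs2CO3, DMF, 60 °C) would give 3-[4-(benzyloxy)phenyl]-1-[2,4,6-tris(benzyloxy)phenyl]propan-1-one F4, whose two open positions on ring A are equivalent. NIS with catalytic TFA in MeCN–CH2Cl2 can then give only one mono-iodide, 3-[4-(benzyloxy)phenyl]-1-[2,4,6-tris(benzyloxy)-3-iodophenyl]propan-1-one F5. One equivalent of BCl3 in CH2Cl2 at −78 °C would cleave a single benzyl ether ortho to the ketone by chelation. The 2'-ether, pushed out of the ring plane by iodine and the acyl group, is the more basic and more strained one and is expected to be the one lost, giving 5.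

**Further compounds**

F1 | step 8 | 1-{4,6-bis(benzyloxy)-2-[4-(benzyloxy)phenyl]-3-iodo-1-benzofuran-7-yl}-3-[4-(benzyloxy)phenyl]propan-1-one | O=C(CCc1ccc(OCc2ccccc2)cc1)c1c(OCc2ccccc2)cc(OCc2ccccc2)c2c(I)c(-c3ccc(OCc4ccccc4)cc3)oc12
F2 | step 8 | 2-[2,4-bis(benzyloxy)phenyl]-4,4,5,5-tetramethyl-1,3,2-dioxaborolane | CC1(C)OB(OC1(C)C)c1ccc(OCc2ccccc2)cc1OCc1ccccc1
F3 | step 5 | {[4-(benzyloxy)phenyl]ethynyl}zinc bromide | Br[Zn]C#Cc1ccc(OCc2ccccc2)cc1
F4 | step 3 | 3-[4-(benzyloxy)phenyl]-1-[2,4,6-tris(benzyloxy)phenyl]propan-1-one | O=C(CCc1ccc(OCc2ccccc2)cc1)c1c(OCc2ccccc2)cc(OCc2ccccc2)cc1OCc1ccccc1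
F5 | step 3 | 3-[4-(benzyloxy)phenyl]-1-[2,4,6-tris(benzyloxy)-3-iodophenyl]propan-1-one | O=C(CCc1ccc(OCc2ccccc2)cc1)c1c(OCc2ccccc2)c(I)c(OCc2ccccc2)cc1OCc1ccccc1
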